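(All runs were computed for an exercise, and the scatter is random.)

A flat reading can mean a flask in balance or a flask with nothing left to turn over, and taking one for the other is the pitfall here.

| setting | teal | blue | flask |
|---|---|---|---|
| solid substrate | 0.059 M | 0.040 M | 0.059 M |
| gas | 14 mM (held) | 14 mM (held) | 14 mM (held) |
| temperature | 70 °C | 65 °C | 70 °C |
| remark | the very flask that is asked about, followed so far | run made earlier |  |
| time |  |  | 15 h |

| run | time / min | target / % | solid substrate / % |
|---|---|---|---|
| teal | 120 | 70.2 | 0 |
| teal | 240 | 70.5 | 0 |
| teal | 300 | 70.7 | 0 |
| teal | 480 | 71.3 | 0 |
| teal | 600 | 69.8 | 0.8 |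
| blue | 4.00 | 2.0 | 82.3 |
| blue | 8.00 | 8.2 | 72.5 |
| blue | 12.0 | 15.6 | 66.6 |
| blue | 15.0 | 20.9 | 60.4 |
| blue | 20.0 | 30.4 | 49.6 |

(scatter of a reading: 0.5 percentage points)

- zeta: change nothing and wait 30 h more
- alpha: at 15 h raise the temperature by 10 K, then wait 30 h
- gamma: at 15 h take out 90% of the target then present, then wait 30 h

- solid, in amounts per volume of the solution: solid substrate
- target that was removed still counts
- the earlier runs were read with a standard deviation of 0.5 percentage points
- at the start none of the solid substrate is in solution
- at the start none of the gas is in solution

1. target, in percent of the solid substrate first charged, at 15 h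
2. the option that brings most further target ("none" if no option brings more than 2 percentage points) (zeta / alpha / gamma / none)
3. target present, with what was taken out counted in, in percent of the solid substrate first charged, after alpha
4. target present, with what was taken out counted in, in percent of the solid substrate first charged, after gamma

1. I begin with the blue run, where a flow can be read. Between 8.00 min and 20.0 min target grows by 0.740 mM min⁻¹. At 20.0 min the share that is neither solid nor target comes to 8.00 mM, which I treat as the hold-up of a tank.

2. Hold-up over flow is a time constant, 10.8 min. I call it the turnover time, the time the blue run takes to pass one hold-up on.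

3. The teal charge equals 7.38 hold-ups, so it should clear in 79.7 min, and 15 h is 11.3 such clearings. But the teal flask is warmer than the blue run, so that figure is rough. The teal solid already reads 0% at 120 min and the gas is held, so I take solid substrate as the limiting reagent.

4. Objection: teal target sticks near 70.5%, leaving 17.4 mM unread, twice the blue hold-up. Could that still be feeding target? From 120 min to 600 min pass 44.4 turnover times of the blue run, yet teal target reads 70.2% and then 69.8%, so I see no lasting flow.

5. Second objection: a balance could hold it there. The teal ratio of target to unread material is 2.39, and the blue run reaches 1.52. Yet its flow reads 0.740 mM min⁻¹ early and 0.760 mM min⁻¹ late, with no slowing on approach. So I take the unread share as lost to an unread product.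

6. I commit to 70.5% at 15 h, with that same value after alpha and after gamma, and no option gaining 2 percentage points.

The forecast gives 70.6%, gamma as best, 69% after alpha and 88% after gamma, reasoning from “a reversible reaction at equilibrium”, and there it differs from my reckoning.

The flask gives 70.2%, best option none, 70.2% after alpha and 70.2% after gamma. The unread share is side product, 29.8% at 900 min, where each side product counts as two, beside dissolved substrate at 0%.

    solid substrate ⇌ dissolved substrate, rate k1*(cs1 - [dissolved substrate]) while solid is left; crystals form when [dissolved substrate] > cs1 (solubility = 9.90 mM, k = 0.300 min⁻¹)
    dissolved substrate + partner → target (k = 16.0 M⁻¹ min⁻¹, Ea = 53.0 kJ mol⁻¹)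
    dissolved substrate + target → side product (k = 1.10 M⁻¹ min⁻¹, Ea = 62.0 kJ mol⁻¹)
    gas ⇌ partner, rate k4*(csat - [partner]) (kL = 0.160 min⁻¹)
    (constants at 70 °C)

The flask's solid substrate, solid and dissolved, takes 63.8 min to clear, which is 5.91 turnover times, while 15 h is 83.3, and 0% stands solid at 900 min.

In the neighbour with 0.24 M of solid substrate, the charge is 30.0 hold-ups, so it should clear in 324 min, giving 2.78 clearings by 15 h. Computed, that flask has 0% of its charge left and target at 39.2%.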